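## Structural features

Atom labels C1–O28 follow the atom order of the target SMILES. The target is a xeniaphyllane-type diterpenoid peroxide on a caryophyllene-like bicycle. Cyclobutane ring A (C11–C14) is trans-fused along C11–C12 to nine-membered ring B (C2, C3, C4, C5, C7, C9, C10, C11, C12). Quaternary C14 carries the methyl C15 and, through C16, the 3,6-dihydro-1,2-dioxin-3-ol ring C (C16, C18, C19, C20, O27, O28). Ring B holds an exocyclic methylene at C2 and a trans-trisubstituted epoxide at C5/C7 with the relative configuration of caryophyllene oxide. Ring C holds the hemiketal OH at C16 and a methyl and an acetoxymethyl group at C20.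

Of the seven stereocentres, C11, C12 and C14 are contiguous on ring A (H-11 and H-12 trans, the C10 chain cis to C15 and trans to C16). C5 and C7 form the epoxide. C16 is a peroxyhemiketal centre that can equilibrate by ring–chain tautomerism. C20 is a fully substituted peroxy carbon, remote from all other centres, and must be set by the reagent.

The fragile parts are the O–O bond (reductants, phosphines, low-valent metals), the peroxyhemiketal, the acetate, and the strained E-olefin or epoxide of ring B, which is prone to transannular reactions in acid. The real difficulty lies in three places: the strained trans-fused ring A with a quaternary carbon next to a tertiary one, the closure of a nine-membered ring around an E-trisubstituted double bond, and C20.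

The key step exploits the fact that the substituent pattern of ring A (chain on C11, C2 on C12, methyl and C16 on C14) is also the pattern of a cyclopentanone made of C2 and C11–C14, where conjugate addition and enolate chemistry are easy. Moving C13 from C2 to C12 takes C2 out of the ring, makes ring A, and leaves C2 as the carboxyl carbon from which ring B is grown.

## Logic of the disconnections

37 ⇒ 36. The C5–O6 and C7–O6 bonds are cut first. A ring-B epoxide would not survive the acid-activated peroxide chemistry that builds ring C, whereas the reverse order only asks a peracid to choose the most electron-rich, strained double bond. This removes two stereocentres. The forward step must oxidise C5=C7 ahead of C2=C1 and C18=C19, on the face that the preferred conformers of ring B expose.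

36 ⇒ 35 ⇒ 33. After removal of the acetate, ring C is cut at C20–O27 and C16–O28. C20 can only be controlled from outside, and an epoxide is the one practical electrophile that lets a peroxide oxygen enter a tertiary carbon stereospecifically. The whole peroxide ring is thereby reduced to an epoxy enone, and the O–O bond appears only at the end. The forward step needs inversion at C20, a Z double bond to bring the hydroperoxide to C16, and tolerance of the ring-B olefins.

33 ⇒ 26 + 29. The C16–C18 bond is cut (through 32 and 31) to give a neopentyl aldehyde and an acetylide. The alkyne provides the Z geometry by semi-hydrogenation, and the cut is convergent. C20 comes from 27 through 28 and 29, so its configuration is bought, not made. The forward step needs only a 1,2-addition whose new carbinol centre is later oxidised away.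

26 ⇒ 23. The C2=C1 bond is cut (carbonyl methylenation) and C16 is returned to a protected alcohol (25, 24). This exposes a C2 ketone, the natural handle for closing ring B. The forward methylenation must tolerate an enolisable, trans-fused ketone.

23 ⇒ 22 ⇒ 21. Ring B is cut at C2–C3. C2 is a carbonyl carbon and a sulfone-stabilised carbanion at C3 turns the closure into a Claisen-type acylation that is driven by the acidity of the product. The E double bond is a bystander in this step. Ring B is reduced to a chain on ring A. The forward step needs high dilution, a preset E-olefin and the trans C11/C12 relationship.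

21 ⇒ 20 ⇒ 19 ⇒ 17. C3–C4 is cut (alkylation of a sulfonyl carbanion by an allylic bromide), then C4–C5 and C7–C8 (carboalumination of a terminal alkyne, then formaldehyde). The syn addition fixes the E geometry, and the chain shrinks to a butynyl group. The ester must survive the aluminium reagent and the sulfonyl anion.

17 ⇒ 14 (key). C12–C13 is cut and C13 is reconnected to C2. Ring A becomes a 2-diazocyclopentanone, in which C11 and C14 can be set by ordinary enone chemistry. The forward step must favour the 1,2-shift over other carbene pathways and must end with C12 trans to the C10 chain.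

14 ⇒ 11 ⇒ 8 + 9. The diazo group is traced to the regiodefined enolate stored in 11, and C10–C11 is cut (conjugate addition). This leaves a 4,4-disubstituted cyclopentenone and a four-carbon halide. The forward addition must enter anti to the larger C14 substituent.

8 ⇒ 6 ⇒ 5 ⇒ 3 ⇒ 1. The C11=C12 unsaturation, the silyl group and the C16 oxygen are removed in turn (C16 comes from a vinyl group), and C14–C16 is cut (catalytic asymmetric conjugate addition). All absolute configuration of rings A and B then rests on one catalytic step on a commercial enone. That step must form a quaternary centre on a five-membered ring with high enantioselectivity.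

## Other disconnections considered

Alternative 1: The cut is C20–O27 together with C16–O28, which opens ring C to the Z-γ,δ-epoxy enone A2 and a peroxide reagent. In the forward step the peroxide opens the epoxide at tertiary C20 with inversion and the new hydroperoxide adds to the C16 ketone, giving dioxinol A1.
- In favour: it is the only disconnection that controls C20, it makes two C–O bonds in one flask, and it introduces the O–O bond at the very end.
- Against, as the organising step: it leaves rings A and B (four stereocentres, the quaternary C14, both strained rings) unsolved, and it runs on the most sensitive substrate of the synthesis.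
- Comparison: for ring C it is the better idea, and the chosen plan has no answer of its own for C20; it is therefore used as step 21 (A2 and A1 are 33 and 35). Mechanistically, a polar substitution at a tertiary centre is less assured in its stereochemical course than the 1,2-shift of the chosen key step. In step count it neither adds nor saves, because both plans need the same carbocycle first. The two disconnections complement each other.

Alternative 2: The cut is C3–C4, which opens ring B to the acyclic β-keto sulfone allylic carbonate A4. In the forward step a zerovalent palladium catalyst ionises the carbonate and the C3 carbanion attacks the primary allyl terminus C4, giving cyclononenone A3.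
- In favour: neutral conditions, a soft nucleophile, and attack at the less substituted terminus, which leads to the nine-membered ring and not to the seven-membered one.
- Against: during a slow medium-ring closure the π-allyl intermediate can exchange the syn and anti substituents at C7. That would erode the E geometry of C5=C7 in favour of the less strained Z ring. Ring A remains unsolved.
- Comparison: A4 is reached in as many steps as 21, and A3 is the silyl analogue of 22, so step economy is equal. The alternative is the milder of the two closures. The chosen route is safer on geometry, because it forms C2–C3 and leaves the olefin untouched. The palladium closure is kept as the fallback for step 11.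

Alternative 3: The cuts are C2–C12 and C14–C16, with the central C12–C14 bond re-formed to give bicyclobutane ester A6. In the forward step an isopropenyl copper reagent adds to bridgehead C12, the central bond breaks, and the C14 ester enolate is trapped by a benzyloxymethyl electrophile, giving cyclobutane A5.
- In favour: this is a true competitor for ring A. It needs no photochemistry and installs three ring-A substituents in one operation. C11/C12 come out trans from backside opening of the exo-substituted A6. The electrophile enters C14 anti to the C11 chain, a hydrogen-versus-alkyl distinction that is stronger than the methyl-versus-silyloxymethyl distinction of step 5. On this point the alternative is better.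
- Against: A6 must be made as a single enantiomer with its chain exo, and there is no counterpart to the catalytic conjugate addition that sets the absolute configuration in the chosen plan. In A5 the future C15 is an ester that must be reduced to a methyl group at a neopentyl position. C2 arrives as an isopropenyl group, so C3 is an unactivated allylic methyl and ring B cannot be closed by carbonyl chemistry at C2.
- Comparison: on structure, the alternative controls C14 better; the chosen plan controls absolute configuration better and delivers C2 at the right oxidation level. On mechanism, strain-release addition and 1,2-shift are both credible. On step economy, the two are about equal up to the cyclobutane, and the alternative is longer afterwards.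

Key step: step 7

**Remarks and assumptions**

- Assumption: (S)-2-methylglycidol 27 and the bromide 9 are taken as purchasable. Otherwise 27 is one Sharpless epoxidation from 2-methylprop-2-en-1-ol, and 9 is one Appel bromination from 4-(trimethylsilyl)but-3-yn-1-ol.
- The configurations of the key-step precursor and product were checked against the target (C10 chain cis to C15, C12 trans to the chain); no correction was needed.
- Design changes to the precursor:
  - The silyl ether is TBDPS, to enlarge the difference between the two C14 substituents.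
  - The diazo group is placed through the trapped enolate of the conjugate addition.
  - The alkynyl SiMe3 group is shed in the key-step flask, because methoxide equilibration of C12 would not spare it.
  - The vinyl nucleophile of step 1 is a silylvinylaluminium reagent.

## Steps

Step 1
Reactants: 1 3-methylcyclopent-2-en-1-one
Product: 3 (R)-3-ethenyl-3-methylcyclopentan-1-one, via silylvinyl ketone 2 (not isolated)
Conditions: HC≡CSiMe3, iBu2AlH, hexanes, 55 °C; then 1, Cu(OTf)2 (5 mol%), chiral sulfonate-bearing N-heterocyclic carbene ligand (5 mol%), THF, −15 → 22 °C; crude 2, CF3CO2H, CHCl3, 22 °C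
Reagents that add atoms: ethynyltrimethylsilane, C#C[Si](C)(C)C
Why: Copper-catalysed enantioselective conjugate addition of a silyl-substituted vinylaluminium reagent to a β-substituted cyclopentenone sets quaternary C14; the ligand enantiomer is chosen for the R ketone. Protodesilylation of the α-silylvinyl group (ipso protonation, β-silyl cation) then leaves the plain vinyl group as the carrier of C16.

Step 2
Reactants: 3 (R)-3-ethenyl-3-methylcyclopentan-1-one
Product: 5 (R)-3-(hydroxymethyl)-3-methylcyclopentan-1-one, via keto aldehyde 4 (not isolated)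
Conditions: O3, CH2Cl2, −78 °C; PPh3, −78 → 22 °C; then NaBH(OAc)3, AcOH (cat.), 22 °C
Reagents that add atoms: ozone, [O-][O+]=O
Why: Ozonolysis with reductive work-up cuts the vinyl group to the C16 aldehyde. The acyloxyborohydride reduces aldehydes far faster than ketones, so the C2 ketone is kept and C14 is not touched.

Step 3
Reactants: 5 (R)-3-(hydroxymethyl)-3-methylcyclopentan-1-one
Product: 6 (R)-3-{[(tert-butyldiphenylsilyl)oxy]methyl}-3-methylcyclopentan-1-one
Conditions: tBuPh2SiCl, imidazole, DMF, 22 °C
Reagents that add atoms: tert-butylchlorodiphenylsilane, CC(C)(C)[Si](Cl)(c1ccccc1)c1ccccc1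
Why: Standard silylation of a primary alcohol. The bulky, non-chelating TBDPS ether is chosen to make the oxymethyl group clearly larger than the methyl group for step 5 and to last until step 14.

Step 4
Reactants: 6 (R)-3-{[(tert-butyldiphenylsilyl)oxy]methyl}-3-methylcyclopentan-1-one
Product: 8 (S)-4-{[(tert-butyldiphenylsilyl)oxy]methyl}-4-methylcyclopent-2-en-1-one, via silyl enol ether 7 (not isolated)
Conditions: LiN(iPr)2, Me3SiCl, THF, −78 °C; then Pd(OAc)2 (10 mol%), O2 (1 atm), DMSO, 22 °C
Reagents that add atoms: none
Why: Saegusa–Ito dehydrogenation. Kinetic deprotonation prefers C12 over the neopentyl C13, and only the C2=C12 enol ether has a β-hydrogen (on C11) because C14 is quaternary, so one enone alone can form and any regioisomeric enol ether returns 6 on work-up.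

Step 5
Reactants: 8 (S)-4-{[(tert-butyldiphenylsilyl)oxy]methyl}-4-methylcyclopent-2-en-1-one; 9 (4-bromobut-1-yn-1-yl)trimethylsilane
Product: 11 (3S,4S)-4-{[(tert-butyldiphenylsilyl)oxy]methyl}-4-methyl-1-[(trimethylsilyl)oxy]-3-[4-(trimethylsilyl)but-3-yn-1-yl]cyclopent-1-ene, via Grignard reagent 10 (not isolated)
Conditions: 9, Mg, THF, 22 °C; then CuBr·SMe2 (20 mol%), Me3SiCl, 8, THF, −78 → −40 °C; Et3N, pentane work-up
Reagents that add atoms: chlorotrimethylsilane, C[Si](C)(C)Cl
Why: Copper-catalysed conjugate addition of a Grignard reagent with silyl chloride acceleration forms C10–C11 and stores the enolate regiospecifically at C2/C12. The reagent should approach C11 anti to the larger silyloxymethyl group on C14, which places the chain cis to C15.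

Step 6
Reactants: 11 (3S,4S)-4-{[(tert-butyldiphenylsilyl)oxy]methyl}-4-methyl-1-[(trimethylsilyl)oxy]-3-[4-(trimethylsilyl)but-3-yn-1-yl]cyclopent-1-ene
Product: 14 (3R,4S)-4-{[(tert-butyldiphenylsilyl)oxy]methyl}-2-diazo-4-methyl-3-[4-(trimethylsilyl)but-3-yn-1-yl]cyclopentan-1-one, via lithium enolate 12 (not isolated), via trifluoroacetyl ketone 13 (not isolated)
Conditions: MeLi (1.0 equiv), THF, −20 → 0 °C; CF3CO2CH2CF3, −78 °C; then MeSO2N3, Et3N, H2O, MeCN, 22 °C
Reagents that add atoms: methanesulfonyl azide, CS(=O)(=O)N=[N+]=[N-]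
Why: The lithium enolate released from the silyl enol ether is C-trifluoroacetylated at C12, and the activated 1,3-dicarbonyl undergoes detrifluoroacetylative diazo transfer (Regitz type), so the diazo group can only end on C12. C11 and C14 are not involved.

Step 7
Reactants: 14 (3R,4S)-4-{[(tert-butyldiphenylsilyl)oxy]methyl}-2-diazo-4-methyl-3-[4-(trimethylsilyl)but-3-yn-1-yl]cyclopentan-1-one
Product: 17 methyl (1R,2S,3S)-2-(but-3-yn-1-yl)-3-{[(tert-butyldiphenylsilyl)oxy]methyl}-3-methylcyclobutane-1-carboxylate, via ketene 15 (not isolated), via silylated ester 16 (not isolated)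
Conditions: hν (medium-pressure Hg lamp, Pyrex, λ > 300 nm), MeOH/THF, 0 °C; then NaOMe (0.5 equiv), MeOH, 40 °C
Reagents that add atoms: methanol, CO
Why: Excitation of the s-cis-locked α-diazo ketone expels N2 and C13 shifts from C2 to C12; this forms C12–C13, contracts the five-membered ring to ring A and leaves C2 as the ketene carbon of 15. Methanol adds to the ketene and the ester enol tautomerises to 16. This is the photochemical Wolff rearrangement of cyclic 2-diazo ketones, the standard ring contraction to cycloalkanecarboxylates. Ring A therefore arises by a 1,2-alkyl shift and not by a four-membered cyclisation, so no closure mode has to compete. C11 and C14 are carried over from steps 1 and 5; the new centre C12 is first set by kinetic protonation of the enol and is then equilibrated by methoxide to the trans relationship with the C10 chain (thermodynamic control on the cyclobutane). The selectivity needed is migration over other carbene reactions (1,2-hydride shift from C11, insertion, addition to the alkyne): the ring holds the diazo ketone in the geometry for concerted migration, the migrating carbon is an unhindered CH2, and irradiation above 300 nm avoids sensitised triplet chemistry and absorption by the TBDPS phenyl groups. The same methoxide treatment removes the alkynyl SiMe3 group, which is no longer needed, so 17 is ready for carboalumination.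

Step 8
Reactants: 17 methyl (1R,2S,3S)-2-(but-3-yn-1-yl)-3-{[(tert-butyldiphenylsilyl)oxy]methyl}-3-methylcyclobutane-1-carboxylate
Product: 19 methyl (1R,2S,3S)-3-{[(tert-butyldiphenylsilyl)oxy]methyl}-2-[(3E)-5-hydroxy-3-methylpent-3-en-1-yl]-3-methylcyclobutane-1-carboxylate, via alkenylalane 18 (not isolated)
Conditions: Me3Al, Cp2ZrCl2 (20 mol%), H2O (1 equiv), CH2Cl2, −25 °C; then (CH2O)n, −25 → 22 °C
Reagents that add atoms: trimethylaluminium, C[Al](C)C; paraformaldehyde (as formaldehyde), C=O
Why: Zirconium-catalysed syn carboalumination (Negishi) of the terminal alkyne puts the methyl group C8 on C7 and aluminium on C5, and the alkenylalane adds to formaldehyde with retention to give the E-trisubstituted allylic alcohol with C4. The water-accelerated low-temperature variant limits contact of Me3Al with the hindered ester.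

Step 9
Reactants: 19 methyl (1R,2S,3S)-3-{[(tert-butyldiphenylsilyl)oxy]methyl}-2-[(3E)-5-hydroxy-3-methylpent-3-en-1-yl]-3-methylcyclobutane-1-carboxylate
Product: 20 methyl (1R,2S,3S)-2-[(3E)-5-bromo-3-methylpent-3-en-1-yl]-3-{[(tert-butyldiphenylsilyl)oxy]methyl}-3-methylcyclobutane-1-carboxylate
Conditions: CBr4, PPh3, CH2Cl2, −20 °C
Reagents that add atoms: tetrabromomethane, BrC(Br)(Br)Br
Why: Appel bromination of a primary allylic alcohol by SN2 displacement of the alkoxyphosphonium ion; the olefin geometry is kept.

Step 10
Reactants: 20 methyl (1R,2S,3S)-2-[(3E)-5-bromo-3-methylpent-3-en-1-yl]-3-{[(tert-butyldiphenylsilyl)oxy]methyl}-3-methylcyclobutane-1-carboxylate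
Product: 21 methyl (1R,2S,3S)-3-{[(tert-butyldiphenylsilyl)oxy]methyl}-3-methyl-2-[(3E)-3-methyl-6-(phenylsulfonyl)hex-3-en-1-yl]cyclobutane-1-carboxylate
Conditions: PhSO2CH3, n-BuLi, THF, −78 °C; then 20, −78 °C
Reagents that add atoms: methyl phenyl sulfone, CS(=O)(=O)c1ccccc1
Why: Alkylation of the lithiated sulfone by the primary allylic bromide forms C3–C4. At −78 °C the SN2 reaction is much faster than addition of the anion to the hindered cyclobutane ester.

Step 11
Reactants: 21 methyl (1R,2S,3S)-3-{[(tert-butyldiphenylsilyl)oxy]methyl}-3-methyl-2-[(3E)-3-methyl-6-(phenylsulfonyl)hex-3-en-1-yl]cyclobutane-1-carboxylate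
Product: 22 (1R,5E,9S,10S)-10-{[(tert-butyldiphenylsilyl)oxy]methyl}-6,10-dimethyl-3-(phenylsulfonyl)bicyclo[7.2.0]undec-5-en-2-one (C3 epimer mixture)
Conditions: LiN(SiMe3)2 (3 equiv), THF, slow addition of 21 (final 2 mM), 0 → 45 °C
Reagents that add atoms: none
Why: Intramolecular Claisen-type acylation of the α-sulfonyl carbanion (C3) by the ester (C2), a known way to medium-ring ketones, closes ring B and is pulled forward by deprotonation of the acidic β-keto sulfone. The E double bond is not involved, and C12 stays trans, its more stable arrangement.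

Step 12
Reactants: 22 (1R,5E,9S,10S)-10-{[(tert-butyldiphenylsilyl)oxy]methyl}-6,10-dimethyl-3-(phenylsulfonyl)bicyclo[7.2.0]undec-5-en-2-one (C3 epimer mixture)
Product: 23 (1R,5E,9S,10S)-10-{[(tert-butyldiphenylsilyl)oxy]methyl}-6,10-dimethylbicyclo[7.2.0]undec-5-en-2-one
Conditions: SmI2, THF/MeOH, −78 °C
Reagents that add atoms: none
Why: Single-electron reductive cleavage of the C–S bond α to the ketone, with protonation of the samarium enolate. At −78 °C the ketone and the olefin are not reduced.

Step 13
Reactants: 23 (1R,5E,9S,10S)-10-{[(tert-butyldiphenylsilyl)oxy]methyl}-6,10-dimethylbicyclo[7.2.0]undec-5-en-2-one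
Product: 24 tert-butyl{[(1S,4E,9R,11S)-4,11-dimethyl-8-methylidenebicyclo[7.2.0]undec-4-en-11-yl]methoxy}diphenylsilane
Conditions: Ph3PCH3Br, KOtBu, THF, 0 → 50 °C
Reagents that add atoms: methyltriphenylphosphonium bromide, C[P+](c1ccccc1)(c1ccccc1)c1ccccc1.[Br-]
Why: Wittig methylenation of the ring-B ketone installs C1, as in the classical end of caryophyllene syntheses. Any enolisation at C12 returns the more stable trans ring fusion.

Step 14
Reactants: 24 tert-butyl{[(1S,4E,9R,11S)-4,11-dimethyl-8-methylidenebicyclo[7.2.0]undec-4-en-11-yl]methoxy}diphenylsilane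
Product: 25 [(1S,4E,9R,11S)-4,11-dimethyl-8-methylidenebicyclo[7.2.0]undec-4-en-11-yl]methanol
Conditions: Bu4NF, THF, 22 → 40 °C
Reagents that add atoms: none
Why: Fluoride cleavage of the silyl ether under non-acidic conditions, which spares the acid-sensitive diene.

Step 15
Reactants: 25 [(1S,4E,9R,11S)-4,11-dimethyl-8-methylidenebicyclo[7.2.0]undec-4-en-11-yl]methanol
Product: 26 (1S,4E,9R,11S)-4,11-dimethyl-8-methylidenebicyclo[7.2.0]undec-4-ene-11-carbaldehyde
Conditions: Pr4NRuO4 (5 mol%), N-methylmorpholine N-oxide, 4 Å MS, CH2Cl2, 22 °C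
Reagents that add atoms: none
Why: Ley–Griffith oxidation under neutral conditions. The aldehyde sits on quaternary C14 and cannot epimerise.

Step 16
Reactants: 27 (S)-(2-methyloxiran-2-yl)methanol
Product: 28 (R)-2-methyloxirane-2-carbaldehyde
Conditions: (COCl)2, DMSO, CH2Cl2, −78 °C; Et3N, −78 → 0 °C; washed solution used directly
Reagents that add atoms: none
Why: Swern oxidation. The stereocentre is quaternary and cannot racemise, and the volatile aldehyde is kept in solution.

Step 17
Reactants: 28 (R)-2-methyloxirane-2-carbaldehyde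
Product: 29 (S)-2-ethynyl-2-methyloxirane
Conditions: dimethyl (1-diazo-2-oxopropyl)phosphonate, K2CO3, MeOH, 0 → 22 °C; extraction, titrated Et2O solution
Reagents that add atoms: dimethyl (1-diazo-2-oxopropyl)phosphonate, CC(=O)C(=[N+]=[N-])P(=O)(OC)OC
Why: Ohira–Bestmann homologation (Seyferth–Gilbert type) converts the non-enolisable aldehyde to the terminal alkyne under mild carbonate conditions that leave the epoxide intact. The descriptor changes only through priorities.

Step 18
Reactants: 26 (1S,4E,9R,11S)-4,11-dimethyl-8-methylidenebicyclo[7.2.0]undec-4-ene-11-carbaldehyde; 29 (S)-2-ethynyl-2-methyloxirane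
Product: 31 1-[(1S,4E,9R,11S)-4,11-dimethyl-8-methylidenebicyclo[7.2.0]undec-4-en-11-yl]-3-[(2S)-2-methyloxiran-2-yl]prop-2-yn-1-ol (C16 epimer mixture), via lithium acetylide 30 (not isolated)
Conditions: 29, n-BuLi, THF, −78 °C; then 26, −78 → −20 °C
Reagents that add atoms: none
Why: 1,2-Addition of a lithium acetylide to the aldehyde forms C16–C18. The new carbinol centre is of no consequence because it is oxidised in step 20.

Step 19
Reactants: 31 1-[(1S,4E,9R,11S)-4,11-dimethyl-8-methylidenebicyclo[7.2.0]undec-4-en-11-yl]-3-[(2S)-2-methyloxiran-2-yl]prop-2-yn-1-ol (C16 epimer mixture)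
Product: 32 (2Z)-1-[(1S,4E,9R,11S)-4,11-dimethyl-8-methylidenebicyclo[7.2.0]undec-4-en-11-yl]-3-[(2S)-2-methyloxiran-2-yl]prop-2-en-1-ol (C16 epimer mixture)
Conditions: H2 (1 atm), Pd/CaCO3 poisoned with Pb(OAc)2, quinoline, EtOAc, 22 °C
Reagents that add atoms: none
Why: Lindlar semi-hydrogenation gives the Z-olefin by syn addition. The alkyne binds the poisoned catalyst far more strongly than the ring-B olefins, and uptake is stopped at one equivalent.

Step 20
Reactants: 32 (2Z)-1-[(1S,4E,9R,11S)-4,11-dimethyl-8-methylidenebicyclo[7.2.0]undec-4-en-11-yl]-3-[(2S)-2-methyloxiran-2-yl]prop-2-en-1-ol (C16 epimer mixture)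
Product: 33 (2Z)-1-[(1S,4E,9R,11S)-4,11-dimethyl-8-methylidenebicyclo[7.2.0]undec-4-en-11-yl]-3-[(2S)-2-methyloxiran-2-yl]prop-2-en-1-one
Conditions: Pr4NRuO4 (5 mol%), N-methylmorpholine N-oxide, 4 Å MS, CH2Cl2, 0 °C
Reagents that add atoms: none
Why: Neutral oxidation of the allylic alcohol to the Z-enone without acid or nucleophile that could isomerise the double bond or open the epoxide.

Step 21
Reactants: 33 (2Z)-1-[(1S,4E,9R,11S)-4,11-dimethyl-8-methylidenebicyclo[7.2.0]undec-4-en-11-yl]-3-[(2S)-2-methyloxiran-2-yl]prop-2-en-1-one
Product: 35 (3R,6R)-3-[(1S,4E,9R,11S)-4,11-dimethyl-8-methylidenebicyclo[7.2.0]undec-4-en-11-yl]-6-(hydroxymethyl)-6-methyl-3,6-dihydro-1,2-dioxin-3-ol, via hydroperoxy enone 34 (not isolated)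
Conditions: anhydrous H2O2 in Et2O (10 equiv), −20 °C; then MoO2(acac)2 (10 mol%), −20 → 10 °C
Reagents that add atoms: hydrogen peroxide, OO
Why: Molybdenum-catalysed perhydrolysis of a 2,2-disubstituted epoxide: the peroxide oxygen attacks the activated tertiary C20 from the side opposite the epoxide oxygen (C20–O27, inversion, S epoxide to R peroxide), directly or through the C16 perhydrate in a 6-exo opening. The hydroperoxide 34 is held next to the ketone by the Z double bond and closes to the peroxyhemiketal (C16–O28); C16 settles by ring–chain equilibration in the anomer with axial OH and with ring A and the CH2OH group equatorial.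

Step 22
Reactants: 35 (3R,6R)-3-[(1S,4E,9R,11S)-4,11-dimethyl-8-methylidenebicyclo[7.2.0]undec-4-en-11-yl]-6-(hydroxymethyl)-6-methyl-3,6-dihydro-1,2-dioxin-3-ol
Product: 36 {(3R,6R)-6-[(1S,4E,9R,11S)-4,11-dimethyl-8-methylidenebicyclo[7.2.0]undec-4-en-11-yl]-6-hydroxy-3-methyl-3,6-dihydro-1,2-dioxin-3-yl}methyl acetate
Conditions: Ac2O (1.2 equiv), pyridine, CH2Cl2, 0 °C
Reagents that add atoms: acetic anhydride, CC(=O)OC(C)=O
Why: Selective acetylation of the primary alcohol; the tertiary hemiketal OH is too hindered to react. Neither peroxy carbon bears a hydrogen, so base-induced peroxide fragmentation has no path.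

Step 23
Reactants: 36 {(3R,6R)-6-[(1S,4E,9R,11S)-4,11-dimethyl-8-methylidenebicyclo[7.2.0]undec-4-en-11-yl]-6-hydroxy-3-methyl-3,6-dihydro-1,2-dioxin-3-yl}methyl acetate
Product: 37 target, the (5S,7S)-epoxide of 36 (C11 S, C12 R, C14 S, C16 R, C20 R)
Conditions: 3-ClC6H4CO3H (1.05 equiv), NaHCO3, CH2Cl2, −20 → 0 °C
Reagents that add atoms: 3-chloroperbenzoic acid, OOC(=O)c1cccc(Cl)c1
Why: Prilezhaev epoxidation of the strained, trisubstituted C5=C7 bond, which is far more nucleophilic than the 1,1-disubstituted C2=C1 and the oxygen-flanked C18=C19 bonds. The peracid should attack the outer face of the preferred ring-B conformers, as it does with caryophyllene, which gives the caryophyllene-oxide relative configuration of the target.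

## Compound list

1 | 3-methylcyclopent-2-en-1-one | CC1=CC(=O)CC1 | starting material
2 | (R)-3-methyl-3-[1-(trimethylsilyl)ethenyl]cyclopentan-1-one | O=C1C[C@](C)(C(=C)[Si](C)(C)C)CC1 | intermediate (not isolated)
3 | (R)-3-ethenyl-3-methylcyclopentan-1-one | O=C1C[C@](C)(C=C)CC1 | intermediate
4 | (R)-1-methyl-3-oxocyclopentane-1-carbaldehyde | O=C1C[C@](C)(C=O)CC1 | intermediate (not isolated)
5 | (R)-3-(hydroxymethyl)-3-methylcyclopentan-1-one | O=C1C[C@](C)(CO)CC1 | intermediate
6 | (R)-3-{[(tert-butyldiphenylsilyl)oxy]methyl}-3-methylcyclopentan-1-one | O=C1C[C@](C)(CO[Si](c2ccccc2)(c2ccccc2)C(C)(C)C)CC1 | intermediate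
7 | (R)-tert-butyl({1-methyl-3-[(trimethylsilyl)oxy]cyclopent-3-en-1-yl}methoxy)diphenylsilane | C[Si](C)(C)OC1=CC[C@@](C)(CO[Si](c2ccccc2)(c2ccccc2)C(C)(C)C)C1 | intermediate (not isolated)
8 | (S)-4-{[(tert-butyldiphenylsilyl)oxy]methyl}-4-methylcyclopent-2-en-1-one | O=C1C[C@](C)(CO[Si](c2ccccc2)(c2ccccc2)C(C)(C)C)C=C1 | intermediate
9 | (4-bromobut-1-yn-1-yl)trimethylsilane | C[Si](C)(C)C#CCCBr | starting material
10 | [4-(trimethylsilyl)but-3-yn-1-yl]magnesium bromide | C[Si](C)(C)C#CCC[Mg]Br | intermediate (not isolated)
11 | (3S,4S)-4-{[(tert-butyldiphenylsilyl)oxy]methyl}-4-methyl-1-[(trimethylsilyl)oxy]-3-[4-(trimethylsilyl)but-3-yn-1-yl]cyclopent-1-ene (chain cis to the C14 methyl) | C[Si](C)(C)C#CCC[C@H]1C=C(O[Si](C)(C)C)C[C@]1(C)CO[Si](c1ccccc1)(c1ccccc1)C(C)(C)C | intermediate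
12 | lithium enolate corresponding to 11 | C[Si](C)(C)C#CCC[C@H]1C=C(O[Li])C[C@]1(C)CO[Si](c1ccccc1)(c1ccccc1)C(C)(C)C | intermediate (not isolated)
13 | (3S,4S)-4-{[(tert-butyldiphenylsilyl)oxy]methyl}-4-methyl-2-(trifluoroacetyl)-3-[4-(trimethylsilyl)but-3-yn-1-yl]cyclopentan-1-one (C12 epimers and enol) | C[Si](C)(C)C#CCC[C@H]1C(C(=O)C(F)(F)F)C(=O)C[C@]1(C)CO[Si](c1ccccc1)(c1ccccc1)C(C)(C)C | intermediate (not isolated)
14 | (3R,4S)-4-{[(tert-butyldiphenylsilyl)oxy]methyl}-2-diazo-4-methyl-3-[4-(trimethylsilyl)but-3-yn-1-yl]cyclopentan-1-one | C[Si](C)(C)C#CCC[C@H]1C(=[N+]=[N-])C(=O)C[C@]1(C)CO[Si](c1ccccc1)(c1ccccc1)C(C)(C)C | intermediate (key-step precursor)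
15 | ring-A ketene, {3-[(tert-butyldiphenylsilyl)oxymethyl]-3-methyl-2-[4-(trimethylsilyl)but-3-yn-1-yl]cyclobutylidene}methanone, C11 and C14 as in 14 | C[Si](C)(C)C#CCC[C@H]1C(=C=O)C[C@]1(C)CO[Si](c1ccccc1)(c1ccccc1)C(C)(C)C | intermediate (not isolated)
16 | methyl 3-{[(tert-butyldiphenylsilyl)oxy]methyl}-3-methyl-2-[4-(trimethylsilyl)but-3-yn-1-yl]cyclobutane-1-carboxylate, C11 and C14 as in 14, C12 as an epimer mixture | C[Si](C)(C)C#CCC[C@H]1C(C[C@]1(C)CO[Si](c1ccccc1)(c1ccccc1)C(C)(C)C)C(=O)OC | intermediate (not isolated)
17 | methyl (1R,2S,3S)-2-(but-3-yn-1-yl)-3-{[(tert-butyldiphenylsilyl)oxy]methyl}-3-methylcyclobutane-1-carboxylate | C#CCC[C@H]1[C@@H](C[C@]1(C)CO[Si](c1ccccc1)(c1ccccc1)C(C)(C)C)C(=O)OC | intermediate (key-step product)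
18 | (E)-alkenyl(dimethyl)alane from 17, Al on C5 cis to the new methyl on C7 | C[Al](C)/C=C(\C)CC[C@H]1[C@@H](C[C@]1(C)CO[Si](c1ccccc1)(c1ccccc1)C(C)(C)C)C(=O)OC | intermediate (not isolated)
19 | methyl (1R,2S,3S)-3-{[(tert-butyldiphenylsilyl)oxy]methyl}-2-[(3E)-5-hydroxy-3-methylpent-3-en-1-yl]-3-methylcyclobutane-1-carboxylate | OC/C=C(\C)CC[C@H]1[C@@H](C[C@]1(C)CO[Si](c1ccccc1)(c1ccccc1)C(C)(C)C)C(=O)OC | intermediate
20 | methyl (1R,2S,3S)-2-[(3E)-5-bromo-3-methylpent-3-en-1-yl]-3-{[(tert-butyldiphenylsilyl)oxy]methyl}-3-methylcyclobutane-1-carboxylate | BrC/C=C(\C)CC[C@H]1[C@@H](C[C@]1(C)CO[Si](c1ccccc1)(c1ccccc1)C(C)(C)C)C(=O)OC | intermediate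
21 | methyl (1R,2S,3S)-3-{[(tert-butyldiphenylsilyl)oxy]methyl}-3-methyl-2-[(3E)-3-methyl-6-(phenylsulfonyl)hex-3-en-1-yl]cyclobutane-1-carboxylate | O=S(=O)(CC/C=C(\C)CC[C@H]1[C@@H](C[C@]1(C)CO[Si](c1ccccc1)(c1ccccc1)C(C)(C)C)C(=O)OC)c1ccccc1 | intermediate
22 | (1R,5E,9S,10S)-10-{[(tert-butyldiphenylsilyl)oxy]methyl}-6,10-dimethyl-3-(phenylsulfonyl)bicyclo[7.2.0]undec-5-en-2-one (C3 epimer mixture) | O=C1C(S(=O)(=O)c3ccccc3)C/C=C(\C)CC[C@H]2[C@H]1C[C@]2(C)CO[Si](c1ccccc1)(c1ccccc1)C(C)(C)C | intermediate
23 | (1R,5E,9S,10S)-10-{[(tert-butyldiphenylsilyl)oxy]methyl}-6,10-dimethylbicyclo[7.2.0]undec-5-en-2-one | O=C1CC/C=C(\C)CC[C@H]2[C@H]1C[C@]2(C)CO[Si](c1ccccc1)(c1ccccc1)C(C)(C)C | intermediate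
24 | tert-butyl{[(1S,4E,9R,11S)-4,11-dimethyl-8-methylidenebicyclo[7.2.0]undec-4-en-11-yl]methoxy}diphenylsilane | C=C1CC/C=C(\C)CC[C@H]2[C@H]1C[C@]2(C)CO[Si](c1ccccc1)(c1ccccc1)C(C)(C)C | intermediate
25 | [(1S,4E,9R,11S)-4,11-dimethyl-8-methylidenebicyclo[7.2.0]undec-4-en-11-yl]methanol | C=C1CC/C=C(\C)CC[C@H]2[C@H]1C[C@]2(C)CO | intermediate
26 | (1S,4E,9R,11S)-4,11-dimethyl-8-methylidenebicyclo[7.2.0]undec-4-ene-11-carbaldehyde | C=C1CC/C=C(\C)CC[C@H]2[C@H]1C[C@]2(C)C=O | intermediate
27 | (S)-(2-methyloxiran-2-yl)methanol | OC[C@@]1(C)CO1 | starting material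
28 | (R)-2-methyloxirane-2-carbaldehyde | O=C[C@@]1(C)CO1 | intermediate
29 | (S)-2-ethynyl-2-methyloxirane | C#C[C@@]1(C)CO1 | intermediate
30 | lithium acetylide of 29 | [Li]C#C[C@@]1(C)CO1 | intermediate (not isolated)
31 | 1-[(1S,4E,9R,11S)-4,11-dimethyl-8-methylidenebicyclo[7.2.0]undec-4-en-11-yl]-3-[(2S)-2-methyloxiran-2-yl]prop-2-yn-1-ol (C16 epimer mixture) | C=C1CC/C=C(\C)CC[C@H]2[C@H]1C[C@]2(C)C(O)C#C[C@@]1(C)CO1 | intermediate
32 | (2Z)-1-[(1S,4E,9R,11S)-4,11-dimethyl-8-methylidenebicyclo[7.2.0]undec-4-en-11-yl]-3-[(2S)-2-methyloxiran-2-yl]prop-2-en-1-ol (C16 epimer mixture) | C=C1CC/C=C(\C)CC[C@H]2[C@H]1C[C@]2(C)C(O)/C=C\[C@@]1(C)CO1 | intermediate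
33 | (2Z)-1-[(1S,4E,9R,11S)-4,11-dimethyl-8-methylidenebicyclo[7.2.0]undec-4-en-11-yl]-3-[(2S)-2-methyloxiran-2-yl]prop-2-en-1-one | C=C1CC/C=C(\C)CC[C@H]2[C@H]1C[C@]2(C)C(=O)/C=C\[C@@]1(C)CO1 | intermediate
34 | (2Z,4R)-1-[(1S,4E,9R,11S)-4,11-dimethyl-8-methylidenebicyclo[7.2.0]undec-4-en-11-yl]-4-hydroperoxy-5-hydroxy-4-methylpent-2-en-1-one | C=C1CC/C=C(\C)CC[C@H]2[C@H]1C[C@]2(C)C(=O)/C=C\[C@](C)(CO)OO | intermediate (not isolated)
35 | (3R,6R)-3-[(1S,4E,9R,11S)-4,11-dimethyl-8-methylidenebicyclo[7.2.0]undec-4-en-11-yl]-6-(hydroxymethyl)-6-methyl-3,6-dihydro-1,2-dioxin-3-ol | C=C1CC/C=C(\C)CC[C@H]2[C@H]1C[C@]2(C)[C@@]1(O)C=C[C@](C)(CO)OO1 | intermediate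
36 | {(3R,6R)-6-[(1S,4E,9R,11S)-4,11-dimethyl-8-methylidenebicyclo[7.2.0]undec-4-en-11-yl]-6-hydroxy-3-methyl-3,6-dihydro-1,2-dioxin-3-yl}methyl acetate | C=C1CC/C=C(\C)CC[C@H]2[C@H]1C[C@]2(C)[C@@]1(O)C=C[C@](C)(COC(C)=O)OO1 | intermediate
37 | CNP0169860.1, the (5S,7S)-epoxide of 36 (C11 S, C12 R, C14 S, C16 R, C20 R in SMILES numbering) | C=C1CC[C@@H]2O[C@@]2(C)CC[C@H]2[C@H]1C[C@]2(C)[C@@]1(O)C=C[C@](C)(COC(C)=O)OO1 | target

## Step count and least certain steps

Total: 23 steps. Longest linear sequence: 21 steps (1–15 and 18–23). The side arm 27 → 29 takes 2 steps (16 and 17).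

**Step 7 (key step).** The excited diazo ketone may be diverted into carbene chemistry (1,2-hydride shift from C11 to an enone, insertion, or addition to the alkyne) in place of ring contraction, and C12 may equilibrate incompletely. Fallback from 11, back at 17, with no free carbene: 11 is treated with 4-methylbenzenesulfonyl azide (MeCN, 50 °C). Dipolar cycloaddition to the silyl enol ether and loss of N2 with the same shift of C13 give, after aqueous work-up, the ring-contracted N-tosyl cyclobutanecarboxamide F1. N-Methylation (MeI, K2CO3, DMF) gives the activated N-methyl-N-tosyl amide F2. NaOMe in MeOH then delivers 17 by methanolysis, C12 equilibration and C-desilylation in one operation.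

**Step 5.** Facial selectivity may be poor, because the CH2–O bond can turn the silyl group away from C11 and the two C14 substituents then differ little near the reacting carbon. Fallback from 11 (as the epimer mixture), back at 14: C11 is erased and reset under catalyst control. Saegusa oxidation of 11 (Pd(OAc)2, O2, DMSO) gives the 3-substituted enone F3. Copper hydride-catalysed asymmetric 1,4-hydrosilylation (Cu(OAc)2·H2O, the appropriate enantiomer of DTBM-SEGPHOS, PhMe2SiH, toluene) delivers hydride to C11 under ligand control and gives the dimethylphenylsilyl enol ether F4. F4 takes the place of 11 in the protocol of step 6 and gives 14.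

**Step 11.** Intermolecular condensation may outrun the nine-membered closure, and the base may deprotonate the ester at C12 in place of C3. Fallback from 19, back at 22, closing C3–C4 instead: 19 is treated with excess lithiated methyl phenyl sulfone to give the β-keto sulfone allylic alcohol F5. Methyl chloroformate and pyridine give the allylic methyl carbonate F6. Pd(PPh3)4 in THF under high dilution ionises the carbonate and lets the C3 carbanion attack C4 (Tsuji–Trost) to give 22.

**Step 21.** Three things may go wrong:
- the C16 carbonyl oxygen of the Z-enone may open the activated epoxide itself (5-exo), giving furan-type products;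
- metal peroxo species may oxidise the ring-B olefins;
- the opening at C20 may drift toward an ionised pathway and lose configuration.

Fallback from 33, back at 35: 33 is isomerised with catalytic I2 under visible light to the E-epoxy enone F7, in which the carbonyl oxygen cannot reach C20. Perhydrolysis as in step 21 gives the E-hydroperoxy enone F8. Irradiation at 350 nm in benzene isomerises the enone double bond, and the Z isomer is removed from the photoequilibrium by closure to 35.

**Step 23.** Facial selectivity may be poor, because it depends on the conformer population of ring B, which the large C14 substituent may shift; C2=C1 may also be over-oxidised. Fallback from 36, back at 37: substrate control is replaced by reagent control. This is a catalytic dioxirane epoxidation with the enantiomer of the fructose-derived Shi ketone that matches the required face (Oxone (2KHSO5·KHSO4·K2SO4), buffered MeCN/dimethoxymethane/H2O, 0 °C). The method is well suited to trans-trisubstituted olefins and makes no new intermediate.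

## Further compounds

F1 | step 7 | 3-{[(tert-butyldiphenylsilyl)oxy]methyl}-3-methyl-N-[(4-methylphenyl)sulfonyl]-2-[4-(trimethylsilyl)but-3-yn-1-yl]cyclobutane-1-carboxamide (C11 and C14 as in 14, C12 epimer mixture) | C[Si](C)(C)C#CCC[C@H]1C(C[C@]1(C)CO[Si](c1ccccc1)(c1ccccc1)C(C)(C)C)C(=O)NS(=O)(=O)c1ccc(C)cc1
F2 | step 7 | N-methyl derivative of F1 | C[Si](C)(C)C#CCC[C@H]1C(C[C@]1(C)CO[Si](c1ccccc1)(c1ccccc1)C(C)(C)C)C(=O)N(C)S(=O)(=O)c1ccc(C)cc1
F3 | step 5 | (S)-4-{[(tert-butyldiphenylsilyl)oxy]methyl}-4-methyl-3-[4-(trimethylsilyl)but-3-yn-1-yl]cyclopent-2-en-1-one | C[Si](C)(C)C#CCCC1=CC(=O)C[C@]1(C)CO[Si](c1ccccc1)(c1ccccc1)C(C)(C)C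
F4 | step 5 | (3S,4S)-4-{[(tert-butyldiphenylsilyl)oxy]methyl}-1-{[dimethyl(phenyl)silyl]oxy}-4-methyl-3-[4-(trimethylsilyl)but-3-yn-1-yl]cyclopent-1-ene | C[Si](C)(C)C#CCC[C@H]1C=C(O[Si](C)(C)c2ccccc2)C[C@]1(C)CO[Si](c1ccccc1)(c1ccccc1)C(C)(C)C
F5 | step 11 | 1-{(1R,2S,3S)-3-{[(tert-butyldiphenylsilyl)oxy]methyl}-2-[(3E)-5-hydroxy-3-methylpent-3-en-1-yl]-3-methylcyclobutyl}-2-(phenylsulfonyl)ethan-1-one | OC/C=C(\C)CC[C@H]1[C@@H](C[C@]1(C)CO[Si](c1ccccc1)(c1ccccc1)C(C)(C)C)C(=O)CS(=O)(=O)c1ccccc1
F6 | step 11 | methyl carbonate of F5 | COC(=O)OC/C=C(\C)CC[C@H]1[C@@H](C[C@]1(C)CO[Si](c1ccccc1)(c1ccccc1)C(C)(C)C)C(=O)CS(=O)(=O)c1ccccc1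
F7 | step 21 | (2E)-1-[(1S,4E,9R,11S)-4,11-dimethyl-8-methylidenebicyclo[7.2.0]undec-4-en-11-yl]-3-[(2S)-2-methyloxiran-2-yl]prop-2-en-1-one | C=C1CC/C=C(\C)CC[C@H]2[C@H]1C[C@]2(C)C(=O)/C=C/[C@@]1(C)CO1
F8 | step 21 | (2E,4R)-1-[(1S,4E,9R,11S)-4,11-dimethyl-8-methylidenebicyclo[7.2.0]undec-4-en-11-yl]-4-hydroperoxy-5-hydroxy-4-methylpent-2-en-1-one | C=C1CC/C=C(\C)CC[C@H]2[C@H]1C[C@]2(C)C(=O)/C=C/[C@](C)(CO)OO
F0 | step 23 | none | none
A1 | alternative 1 | ring-C dioxinol with free primary alcohol (identical with 35) | C=C1CC/C=C(\C)CC[C@H]2[C@H]1C[C@]2(C)[C@@]1(O)C=C[C@](C)(CO)OO1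
A2 | alternative 1 | Z-γ,δ-epoxy enone (identical with 33) | C=C1CC/C=C(\C)CC[C@H]2[C@H]1C[C@]2(C)C(=O)/C=C\[C@@]1(C)CO1
A3 | alternative 2 | ring-A/B cyclononenone with C3 sulfone and tert-butyldimethylsilyl ether (C3 epimer mixture) | O=C1C(S(=O)(=O)c3ccccc3)C/C=C(\C)CC[C@H]2[C@H]1C[C@]2(C)CO[Si](C)(C)C(C)(C)C
A4 | alternative 2 | acyclic β-keto sulfone E-allylic methyl carbonate with tert-butyldimethylsilyl ether | COC(=O)OC/C=C(\C)CC[C@H]1[C@@H](C[C@]1(C)CO[Si](C)(C)C(C)(C)C)C(=O)CS(=O)(=O)c1ccccc1
A5 | alternative 3 | tert-butyl 1-[(benzyloxy)methyl]-3-(prop-1-en-2-yl)-2-[4-(trimethylsilyl)but-3-yn-1-yl]cyclobutane-1-carboxylate (chain trans to isopropenyl and to benzyloxymethyl) | C[Si](C)(C)C#CCC[C@H]1[C@@H](C[C@]1(C(=O)OC(C)(C)C)COCc2ccccc2)C(C)=C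
A6 | alternative 3 | tert-butyl 2-exo-[4-(trimethylsilyl)but-3-yn-1-yl]bicyclo[1.1.0]butane-1-carboxylate | CC(C)(C)OC(=O)[C@]12C[C@H]1[C@@H]2CCC#C[Si](C)(C)C
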